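**Retrosynthetic overview**

- The strategy rests on the cis-2,3-dihydrobenzofuran (O1–C2–C3–C3a–C7a, fused to ring C): its C2–C3 bond joins the benzylic ether carbon C2, which carries syringyl ring B, to C3, which carries the CH2OH carbon, with the two substituents cis (2R,3R).
- Last disconnection, the arylglycerol arm: C7–OH from chelation-controlled reduction of an aryl ketone (ring A Grignard reagent plus Weinreb amide); the C8–O(ring B) ether from Mitsunobu inversion of a methyl (R)-glycerate derivative with the ring B phenol.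
- Key disconnection, C2–C3: the cis ester 17 from aryldiazoacetate 16 by enantioselective intramolecular rhodium-carbenoid 1,5-C–H insertion into the ring C–O–CH2–ring B ether.
- Diazo ester 16 from an arylacetate made by allylation, Claisen rearrangement and oxidative cleavage on an eugenol-derived ring C, etherified with a syringaldehyde-derived benzyl alcohol.
- Ring order: rings A, B and C are bought as arenes; the dihydrofuran ring is the only ring closed (step 12).

Key step: step 12

Assumption: Rh2(S-PTTL)4 is taken to deliver the (2R,3S) ester, by analogy with simpler 2-(benzyloxy)aryl diazoacetates; should the sense be opposite, Rh2(R-PTTL)4 is used with no other change.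

Abbreviations: TBS = tert-butyldimethylsilyl; TIPS = triisopropylsilyl; 9-BBN = 9-borabicyclo[3.3.1]nonane; DIAD = diisopropyl azodicarboxylate; p-ABSA = 4-acetamidobenzenesulfonyl azide; Rh2(S-PTTL)4 = dirhodium tetrakis[N-phthaloyl-(S)-tert-leucinate].

**Step 1**
Reactants: 1 eugenol (4-allyl-2-methoxyphenol)
Product: 3 3-(4-hydroxy-3-methoxyphenyl)propan-1-ol, via bis(9-BBN) adduct 2 (not isolated)
Conditions: 9-BBN (2.2 equiv), THF, 0 °C → rt; then NaOH aq, H2O2, 0 °C
Reagents that add atoms: hydrogen peroxide, OO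
Why: Anti-Markovnikov hydroboration–oxidation of the terminal alkene, in which one equivalent of the bulky borane is taken up by the phenol O–H and the second places boron on the terminal carbon.

**Step 2**
Reactants: 3 3-(4-hydroxy-3-methoxyphenyl)propan-1-ol; 4 allyl bromide
Product: 5 3-[4-(allyloxy)-3-methoxyphenyl]propan-1-ol
Conditions: K2CO3, acetone, reflux
Reagents that add atoms: none
Why: Williamson etherification in which carbonate ionises only the phenol, so the aliphatic alcohol is left untouched.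

**Step 3**
Reactants: 5 3-[4-(allyloxy)-3-methoxyphenyl]propan-1-ol
Product: 6 1-(allyloxy)-2-methoxy-4-[3-(TBS-oxy)propyl]benzene
Conditions: TBSCl, imidazole, DMF, rt
Reagents that add atoms: tert-butyldimethylsilyl chloride, CC(C)(C)[Si](C)(C)Cl
Why: Standard silylation of the only hydroxyl group, giving an ether that tolerates the thermal, oxidative and basic steps up to the carbenoid closure.

**Step 4**
Reactants: 6 1-(allyloxy)-2-methoxy-4-[3-(TBS-oxy)propyl]benzene
Product: 7 2-allyl-6-methoxy-4-[3-(TBS-oxy)propyl]phenol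
Conditions: PhNEt2, 195 °C, sealed vessel
Reagents that add atoms: none
Why: Aromatic Claisen rearrangement ([3,3]-sigmatropic shift then tautomerisation), regiospecific because only one ortho position is free.

**Step 5**
Reactants: 8 syringaldehyde (4-hydroxy-3,5-dimethoxybenzaldehyde)
Product: 9 3,5-dimethoxy-4-(TIPS-oxy)benzaldehyde
Conditions: TIPSCl, imidazole, DMF, rt → 40 °C
Reagents that add atoms: triisopropylsilyl chloride, CC(C)[Si](Cl)(C(C)C)C(C)C
Why: Silylation of the acidic phenol with a bulky group that resists the later basic steps and prevents quinone-methide formation from the para-oxygenated benzyl unit.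

**Step 6**
Reactants: 9 3,5-dimethoxy-4-(TIPS-oxy)benzaldehyde
Product: 10 [3,5-dimethoxy-4-(TIPS-oxy)phenyl]methanol
Conditions: NaBH4, THF/EtOH, 0 °C
Reagents that add atoms: none
Why: Borohydride reduction of the aldehyde, kept short and cold so that the aryl silyl ether is not solvolysed.

**Step 7**
Reactants: 7 2-allyl-6-methoxy-4-[3-(TBS-oxy)propyl]phenol; 10 [3,5-dimethoxy-4-(TIPS-oxy)phenyl]methanol
Product: 11 1-allyl-2-[3,5-dimethoxy-4-(TIPS-oxy)benzyloxy]-3-methoxy-5-[3-(TBS-oxy)propyl]benzene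
Conditions: PPh3, DIAD, THF, 0 °C → rt
Reagents that add atoms: none
Why: Mitsunobu etherification in which the primary benzylic alcohol is activated as its oxyphosphonium ion and displaced by the phenoxide under neutral conditions that spare both silyl ethers.

**Step 8**
Reactants: 11 1-allyl-2-[3,5-dimethoxy-4-(TIPS-oxy)benzyloxy]-3-methoxy-5-[3-(TBS-oxy)propyl]benzene
Product: 13 2-{2-[3,5-dimethoxy-4-(TIPS-oxy)benzyloxy]-3-methoxy-5-[3-(TBS-oxy)propyl]phenyl}acetaldehyde, via vicinal diol 12 (not isolated)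
Conditions: OsO4 (cat.), NaIO4, 2,6-lutidine, dioxane/H2O, rt
Reagents that add atoms: osmium tetroxide, O=[Os](=O)(=O)=O, with its oxygen restored from sodium periodate, [Na+].[O-]I(=O)(=O)=O
Why: Lemieux–Johnson cleavage (dihydroxylation then periodate scission) of the only alkene, chosen over ozone to spare the electron-rich arenes.

**Step 9**
Reactants: 13 2-{2-[3,5-dimethoxy-4-(TIPS-oxy)benzyloxy]-3-methoxy-5-[3-(TBS-oxy)propyl]phenyl}acetaldehyde
Product: 14 2-{2-[3,5-dimethoxy-4-(TIPS-oxy)benzyloxy]-3-methoxy-5-[3-(TBS-oxy)propyl]phenyl}acetic acid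
Conditions: NaClO2, NaH2PO4, 2-methyl-2-butene, tBuOH/H2O, 0 °C → rt
Reagents that add atoms: sodium chlorite, [Na+].[O-]Cl=O
Why: Pinnick oxidation of the crude aldehyde, with the alkene scavenger removing HOCl before it can chlorinate the arenes.

**Step 10**
Reactants: 14 2-{2-[3,5-dimethoxy-4-(TIPS-oxy)benzyloxy]-3-methoxy-5-[3-(TBS-oxy)propyl]phenyl}acetic acid
Product: 15 methyl 2-{2-[3,5-dimethoxy-4-(TIPS-oxy)benzyloxy]-3-methoxy-5-[3-(TBS-oxy)propyl]phenyl}acetate
Conditions: TMSCHN2, toluene/MeOH, 0 °C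
Reagents that add atoms: trimethylsilyldiazomethane, C[Si](C)(C)C=[N+]=[N-]
Why: Neutral O-methylation of the acid by diazomethane released in the flask, which avoids base near the aryl silyl ether.

**Step 11**
Reactants: 15 methyl 2-{2-[3,5-dimethoxy-4-(TIPS-oxy)benzyloxy]-3-methoxy-5-[3-(TBS-oxy)propyl]phenyl}acetate
Product: 16 methyl 2-diazo-2-{2-[3,5-dimethoxy-4-(TIPS-oxy)benzyloxy]-3-methoxy-5-[3-(TBS-oxy)propyl]phenyl}acetate
Conditions: p-ABSA, DBU, MeCN, 0 °C → rt
Reagents that add atoms: 4-acetamidobenzenesulfonyl azide, CC(=O)Nc1ccc(cc1)S(=O)(=O)N=[N+]=[N-]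
Why: Regitz diazo transfer to the benzylic ester enolate, the usual entry to aryldiazoacetates carrying an ortho alkoxy group.

**Step 12**
Reactants: 16 methyl 2-diazo-2-{2-[3,5-dimethoxy-4-(TIPS-oxy)benzyloxy]-3-methoxy-5-[3-(TBS-oxy)propyl]phenyl}acetate
Product: 17 methyl (2R,3S)-2-[3,5-dimethoxy-4-(TIPS-oxy)phenyl]-7-methoxy-5-[3-(TBS-oxy)propyl]-2,3-dihydro-1-benzofuran-3-carboxylate (cis)
Conditions: Rh2(S-PTTL)4 (2 mol %), toluene, −78 → −40 °C, slow addition of 16
Reagents that add atoms: none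
Why: Rh2(S-PTTL)4 expels N2 from 16 to give a donor/acceptor rhodium carbenoid whose electrophilic carbon takes up a benzylic O–CH2 hydrogen and its carbon in one concerted, hydride-transfer-like three-centre transition state; the closest known reaction type is the enantioselective dirhodium-catalysed intramolecular C–H insertion of 2-(benzyloxy)aryl diazoacetates to cis-2-aryl-2,3-dihydrobenzofuran-3-carboxylates. The dihydrofuran ring is closed as a five-membered ring by 1,5-insertion, the new C2–C3 bond joining the carbenoid carbon to the ether carbon five atoms away. C3 is set by the carbenoid face that the chiral carboxylate pocket leaves open and C2 by which of the two enantiotopic benzylic hydrogens is taken, so the absolute sense and the cis relation (aryl and ester on the same side of the compact transition state) are both under kinetic catalyst control. The step needs site selectivity, cis selectivity and enantioselectivity: the only C–H bond within reach of a five-membered closure is the O–CH2, activated by the ether oxygen and by the electron-rich silyloxy-dimethoxyphenyl ring, while the methoxy C–H bonds cannot reach the carbenoid carbon. Low temperature, a non-polar solvent and the absence of base keep the kinetic cis ester from epimerising at C3 to trans.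

**Step 13**
Reactants: 17 methyl (2R,3S)-2-[3,5-dimethoxy-4-(TIPS-oxy)phenyl]-7-methoxy-5-[3-(TBS-oxy)propyl]-2,3-dihydro-1-benzofuran-3-carboxylate
Product: 18 {(2R,3R)-2-[3,5-dimethoxy-4-(TIPS-oxy)phenyl]-7-methoxy-5-[3-(TBS-oxy)propyl]-2,3-dihydro-1-benzofuran-3-yl}methanol
Conditions: iBu2AlH (3 equiv), CH2Cl2, −78 → −40 °C; KNaC4H4O6 aq (potassium sodium tartrate)
Reagents that add atoms: none
Why: Ester reduction by a Lewis-acidic, non-basic hydride at low temperature, so that C3 (now labelled R only through a priority change) keeps its cis configuration and stops being epimerisable.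

**Step 14**
Reactants: 18 {(2R,3R)-2-[3,5-dimethoxy-4-(TIPS-oxy)phenyl]-7-methoxy-5-[3-(TBS-oxy)propyl]-2,3-dihydro-1-benzofuran-3-yl}methanol
Product: 19 (2R,3R)-3-[(TBS-oxy)methyl]-2-[3,5-dimethoxy-4-(TIPS-oxy)phenyl]-7-methoxy-5-[3-(TBS-oxy)propyl]-2,3-dihydro-1-benzofuran
Conditions: TBSCl, imidazole, CH2Cl2, 0 °C → rt
Reagents that add atoms: tert-butyldimethylsilyl chloride, CC(C)(C)[Si](C)(C)Cl
Why: Routine silylation of the primary alcohol, so that only the ring B phenol reacts in the later Mitsunobu and organomagnesium steps.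

**Step 15**
Reactants: 19 (2R,3R)-3-[(TBS-oxy)methyl]-2-[3,5-dimethoxy-4-(TIPS-oxy)phenyl]-7-methoxy-5-[3-(TBS-oxy)propyl]-2,3-dihydro-1-benzofuran
Product: 20 4-{(2R,3R)-3-[(TBS-oxy)methyl]-7-methoxy-5-[3-(TBS-oxy)propyl]-2,3-dihydro-1-benzofuran-2-yl}-2,6-dimethoxyphenol
Conditions: Bu4NF/AcOH (1:1, 1.2 equiv), THF, 0 °C
Reagents that add atoms: none
Why: Chemoselective fluoride cleavage of the aryl silyl ether (phenoxide is the better leaving group than alkoxide), buffered so that no free para-phenoxide can open the cis-dihydrofuran through a quinone methide.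

**Step 16**
Reactants: 21 methyl (R)-2,2-dimethyl-1,3-dioxolane-4-carboxylate
Product: 22 methyl (R)-2,3-dihydroxypropanoate
Conditions: Amberlyst-15 (H+ resin), MeOH, rt
Reagents that add atoms: none
Why: Acid-catalysed transacetalisation to methanol, which frees the diol without touching the methyl ester or the stereocentre.

**Step 17**
Reactants: 22 methyl (R)-2,3-dihydroxypropanoate
Product: 23 methyl (R)-3-(TBS-oxy)-2-hydroxypropanoate
Conditions: TBSCl (1.05 equiv), imidazole, CH2Cl2, −10 °C
Reagents that add atoms: tert-butyldimethylsilyl chloride, CC(C)(C)[Si](C)(C)Cl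
Why: Sterically controlled monosilylation of the primary hydroxyl, leaving the secondary α-hydroxyl free for the ether formation.

**Step 18**
Reactants: 20 4-{(2R,3R)-3-[(TBS-oxy)methyl]-7-methoxy-5-[3-(TBS-oxy)propyl]-2,3-dihydro-1-benzofuran-2-yl}-2,6-dimethoxyphenol; 23 methyl (R)-3-(TBS-oxy)-2-hydroxypropanoate
Product: 24 methyl (S)-3-(TBS-oxy)-2-(4-{(2R,3R)-3-[(TBS-oxy)methyl]-7-methoxy-5-[3-(TBS-oxy)propyl]-2,3-dihydro-1-benzofuran-2-yl}-2,6-dimethoxyphenoxy)propanoate
Conditions: PPh3, DIAD, toluene, 0 °C → rt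
Reagents that add atoms: none
Why: Mitsunobu reaction of an α-hydroxy ester with a phenol, an SN2 displacement with clean inversion that turns the (R)-carbinol into the (S)-aryl ether and so sets C8 from the chiral pool.

**Step 19**
Reactants: 24 methyl (S)-3-(TBS-oxy)-2-(aryloxy)propanoate (aryl = the ring B unit of 20)
Product: 25 (S)-3-(TBS-oxy)-N-methoxy-N-methyl-2-(4-{(2R,3R)-3-[(TBS-oxy)methyl]-7-methoxy-5-[3-(TBS-oxy)propyl]-2,3-dihydro-1-benzofuran-2-yl}-2,6-dimethoxyphenoxy)propanamide
Conditions: MeNH(OMe)·HCl, iPrMgCl, THF, −20 °C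
Reagents that add atoms: N,O-dimethylhydroxylamine hydrochloride, CNOC.Cl
Why: Direct ester aminolysis by the chloromagnesium amide (Weinreb amide formation), run cold so that the α-aryloxy stereocentre is neither enolised nor lost by β-elimination.

**Step 20**
Reactants: 26 4-bromo-2-methoxyphenol
Product: 27 (4-bromo-2-methoxyphenoxy)triisopropylsilane
Conditions: TIPSCl, imidazole, DMF, rt
Reagents that add atoms: triisopropylsilyl chloride, CC(C)[Si](Cl)(C(C)C)C(C)C
Why: Phenol silylation with a group robust enough for Grignard formation and for a position para to the later ketone.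

**Step 21**
Reactants: 27 (4-bromo-2-methoxyphenoxy)triisopropylsilane; 25 the Weinreb amide
Product: 29 (S)-3-(TBS-oxy)-1-[3-methoxy-4-(TIPS-oxy)phenyl]-2-(4-{(2R,3R)-3-[(TBS-oxy)methyl]-7-methoxy-5-[3-(TBS-oxy)propyl]-2,3-dihydro-1-benzofuran-2-yl}-2,6-dimethoxyphenoxy)propan-1-one, via arylmagnesium bromide 28 (not isolated)
Conditions: 27, Mg, THF, 40 °C; then 25, THF, 0 °C; NH4Cl aq
Reagents that add atoms: none
Why: Weinreb ketone synthesis, in which the magnesium chelate of the tetrahedral adduct holds until work-up, preventing over-addition and keeping the α-centre from enolising under the basic reagent.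

**Step 22**
Reactants: 29 the (S)-α-aryloxy ketone
Product: 30 (1R,2S)-3-(TBS-oxy)-1-[3-methoxy-4-(TIPS-oxy)phenyl]-2-(4-{(2R,3R)-3-[(TBS-oxy)methyl]-7-methoxy-5-[3-(TBS-oxy)propyl]-2,3-dihydro-1-benzofuran-2-yl}-2,6-dimethoxyphenoxy)propan-1-ol
Conditions: Zn(BH4)2, Et2O, −30 → 0 °C
Reagents that add atoms: none
Why: Chelation-controlled (Cram chelate) ketone reduction in which zinc bridges the carbonyl oxygen and the ring B aryloxy oxygen (assisted by an ortho methoxy group) and hydride enters on the side of H8, giving the anti (erythro) 7R alcohol, while the bulky non-coordinating C9 silyl ether blocks the competing six-membered chelate that would lead to threo.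

**Step 23**
Reactants: 30 the (1R,2S) tetrasilyl ether
Product: 31 (1R,2S)-1-(4-hydroxy-3-methoxyphenyl)-2-{4-[(2R,3R)-3-(hydroxymethyl)-5-(3-hydroxypropyl)-7-methoxy-2,3-dihydro-1-benzofuran-2-yl]-2,6-dimethoxyphenoxy}propane-1,3-diol (target)
Conditions: Bu4NF/AcOH (1:1, excess), THF, rt
Reagents that add atoms: none
Why: Global fluoride desilylation of three alkyl TBS ethers and the aryl TIPS ether, buffered so that neither the benzylic carbinol C7 nor the benzylic ether C2 is ionised or epimerised.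

**Compound list**

1 | eugenol | COc1cc(CC=C)ccc1O | starting material
2 | bis(9-BBN) adduct of eugenol (B-alkyl and B-aryloxy) | COc1cc(CCCB2C3CCCC2CCC3)ccc1OB1C2CCCC1CCC2 | intermediate
3 | 3-(4-hydroxy-3-methoxyphenyl)propan-1-ol | COc1cc(CCCO)ccc1O | intermediate
4 | allyl bromide | C=CCBr | starting material
5 | 3-[4-(allyloxy)-3-methoxyphenyl]propan-1-ol | C=CCOc1ccc(CCCO)cc1OC | intermediate
6 | 1-(allyloxy)-2-methoxy-4-[3-(TBS-oxy)propyl]benzene | C=CCOc1ccc(CCCO[Si](C)(C)C(C)(C)C)cc1OC | intermediate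
7 | 2-allyl-6-methoxy-4-[3-(TBS-oxy)propyl]phenol | C=CCc1cc(CCCO[Si](C)(C)C(C)(C)C)cc(OC)c1O | intermediate
8 | syringaldehyde | COc1cc(C=O)cc(OC)c1O | starting material
9 | 3,5-dimethoxy-4-(TIPS-oxy)benzaldehyde | COc1cc(C=O)cc(OC)c1O[Si](C(C)C)(C(C)C)C(C)C | intermediate
10 | [3,5-dimethoxy-4-(TIPS-oxy)phenyl]methanol | COc1cc(CO)cc(OC)c1O[Si](C(C)C)(C(C)C)C(C)C | intermediate
11 | 1-allyl-2-[3,5-dimethoxy-4-(TIPS-oxy)benzyloxy]-3-methoxy-5-[3-(TBS-oxy)propyl]benzene | C=CCc1cc(CCCO[Si](C)(C)C(C)(C)C)cc(OC)c1OCc1cc(OC)c(O[Si](C(C)C)(C(C)C)C(C)C)c(OC)c1 | intermediate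
12 | 3-aryl-propane-1,2-diol from 11 (racemic at the carbinol) | OCC(O)Cc1cc(CCCO[Si](C)(C)C(C)(C)C)cc(OC)c1OCc1cc(OC)c(O[Si](C(C)C)(C(C)C)C(C)C)c(OC)c1 | intermediate
13 | arylacetaldehyde | O=CCc1cc(CCCO[Si](C)(C)C(C)(C)C)cc(OC)c1OCc1cc(OC)c(O[Si](C(C)C)(C(C)C)C(C)C)c(OC)c1 | intermediate
14 | arylacetic acid | OC(=O)Cc1cc(CCCO[Si](C)(C)C(C)(C)C)cc(OC)c1OCc1cc(OC)c(O[Si](C(C)C)(C(C)C)C(C)C)c(OC)c1 | intermediate
15 | methyl arylacetate | COC(=O)Cc1cc(CCCO[Si](C)(C)C(C)(C)C)cc(OC)c1OCc1cc(OC)c(O[Si](C(C)C)(C(C)C)C(C)C)c(OC)c1 | intermediate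
16 | methyl aryldiazoacetate (key-step precursor) | COC(=O)C(=[N+]=[N-])c1cc(CCCO[Si](C)(C)C(C)(C)C)cc(OC)c1OCc1cc(OC)c(O[Si](C(C)C)(C(C)C)C(C)C)c(OC)c1 | intermediate
17 | methyl (2R,3S)-cis-2-aryl-2,3-dihydrobenzofuran-3-carboxylate (key-step product) | COc1cc(cc(OC)c1O[Si](C(C)C)(C(C)C)C(C)C)[C@@H]1Oc2c(OC)cc(CCCO[Si](C)(C)C(C)(C)C)cc2[C@@H]1C(=O)OC | intermediate
18 | (2R,3R)-3-hydroxymethyl dihydrobenzofuran | COc1cc(cc(OC)c1O[Si](C(C)C)(C(C)C)C(C)C)[C@@H]1Oc2c(OC)cc(CCCO[Si](C)(C)C(C)(C)C)cc2[C@@H]1CO | intermediate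
19 | (2R,3R)-bis-TBS ether, ring B TIPS ether | COc1cc(cc(OC)c1O[Si](C(C)C)(C(C)C)C(C)C)[C@@H]1Oc2c(OC)cc(CCCO[Si](C)(C)C(C)(C)C)cc2[C@@H]1CO[Si](C)(C)C(C)(C)C | intermediate
20 | (2R,3R)-bis-TBS ether, free ring B phenol | COc1cc(cc(OC)c1O)[C@@H]1Oc2c(OC)cc(CCCO[Si](C)(C)C(C)(C)C)cc2[C@@H]1CO[Si](C)(C)C(C)(C)C | intermediate
21 | methyl (R)-2,2-dimethyl-1,3-dioxolane-4-carboxylate | COC(=O)[C@H]1COC(C)(C)O1 | starting material
22 | methyl (R)-2,3-dihydroxypropanoate | COC(=O)[C@H](O)CO | intermediate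
23 | methyl (R)-3-(TBS-oxy)-2-hydroxypropanoate | COC(=O)[C@H](O)CO[Si](C)(C)C(C)(C)C | intermediate
24 | methyl (S)-2-aryloxy-3-(TBS-oxy)propanoate | COC(=O)[C@H](CO[Si](C)(C)C(C)(C)C)Oc1c(OC)cc(cc1OC)[C@@H]1Oc2c(OC)cc(CCCO[Si](C)(C)C(C)(C)C)cc2[C@@H]1CO[Si](C)(C)C(C)(C)C | intermediate
25 | (S)-Weinreb amide | CON(C)C(=O)[C@H](CO[Si](C)(C)C(C)(C)C)Oc1c(OC)cc(cc1OC)[C@@H]1Oc2c(OC)cc(CCCO[Si](C)(C)C(C)(C)C)cc2[C@@H]1CO[Si](C)(C)C(C)(C)C | intermediate
26 | 4-bromo-2-methoxyphenol | COc1cc(Br)ccc1O | starting material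
27 | (4-bromo-2-methoxyphenoxy)triisopropylsilane | COc1cc(Br)ccc1O[Si](C(C)C)(C(C)C)C(C)C | intermediate
28 | [3-methoxy-4-(TIPS-oxy)phenyl]magnesium bromide | COc1cc([Mg]Br)ccc1O[Si](C(C)C)(C(C)C)C(C)C | intermediate
29 | (S)-α-aryloxy aryl ketone | COc1cc(ccc1O[Si](C(C)C)(C(C)C)C(C)C)C(=O)[C@H](CO[Si](C)(C)C(C)(C)C)Oc1c(OC)cc(cc1OC)[C@@H]1Oc2c(OC)cc(CCCO[Si](C)(C)C(C)(C)C)cc2[C@@H]1CO[Si](C)(C)C(C)(C)C | intermediate
30 | (1R,2S)-erythro alcohol, tetrasilyl ether | COc1cc(ccc1O[Si](C(C)C)(C(C)C)C(C)C)[C@@H](O)[C@H](CO[Si](C)(C)C(C)(C)C)Oc1c(OC)cc(cc1OC)[C@@H]1Oc2c(OC)cc(CCCO[Si](C)(C)C(C)(C)C)cc2[C@@H]1CO[Si](C)(C)C(C)(C)C | intermediate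
31 | CNP0301567.1 | COc1cc([C@@H](O)[C@H](CO)Oc2c(OC)cc([C@@H]3Oc4c(OC)cc(CCCO)cc4[C@@H]3CO)cc2OC)ccc1O | target

**Step count**

Total steps: 23. Longest linear sequence: 18 steps (from eugenol: steps 1–4, 7–15, 18, 19, 21–23).

**Steps most likely to fail**

1. Step 12. The heavily oxygenated substrate, with a methoxy group flanking the benzyloxy group, may give weak enantio-induction, leakage to the trans isomer or carbene dimerisation. Fallback, from 16: the insertion is run with an achiral bulky dirhodium carboxylate, Rh2(O2CCPh3)4 (CH2Cl2, 0 °C), a class expected to favour the kinetic cis product. This should give 17 as a racemate with its enantiomer, methyl (2S,3R)-cis-2-aryl-2,3-dihydrobenzofuran-3-carboxylate F1. Reduction with iBu2AlH as in step 13 gives 18 together with the (2S,3S) alcohol F2. The enantiomers are separated by preparative chromatography on a chiral stationary phase (lipase-mediated acylation as an alternative), and 18 re-enters the route at step 14. Absolute control then comes from resolution, not from the catalyst.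

2. Step 22. If the zinc chelate to the hindered aryloxy oxygen does not form, Felkin–Anh attack takes over and facial selectivity erodes or reverses towards the threo alcohol. Fallback, from 25: the Weinreb amide is reduced with iBu2AlH (THF, −78 °C) to the (S)-2-aryloxy-3-(TBS-oxy)propanal F3. The Grignard reagent 28 is then added at −78 °C in THF under non-chelating conditions. For addition to the aldehyde the Felkin–Anh mode (aryloxy group anti to the incoming nucleophile) leads to the same anti (1R,2S) alcohol, so the route is rejoined at 30. The C7 stereocentre is thus made by C–C bond formation, not by hydride delivery, and the very preference that would spoil the reduction is put to use.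

3. Step 18. The 2,6-dimethoxyphenol is hindered, so displacement at the secondary oxyphosphonium centre may be slow, with elimination or alkylation of the hydrazide competing. Fallback, from 23: the alcohol is converted with Tf2O and 2,6-lutidine (CH2Cl2, −78 °C) into methyl (R)-3-(TBS-oxy)-2-(trifluoromethylsulfonyloxy)propanoate F4. This is displaced by the phenoxide of 20 (Cs2CO3, MeCN, 0 °C) in an SN2 reaction with inversion, rejoining the route at 24.

**Further compounds**

F1 | step 12 | methyl (2S,3R)-cis-2-aryl-2,3-dihydrobenzofuran-3-carboxylate (enantiomer of 17) | COc1cc(cc(OC)c1O[Si](C(C)C)(C(C)C)C(C)C)[C@H]1Oc2c(OC)cc(CCCO[Si](C)(C)C(C)(C)C)cc2[C@H]1C(=O)OC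
F2 | step 12 | (2S,3S)-3-hydroxymethyl dihydrobenzofuran (enantiomer of 18) | COc1cc(cc(OC)c1O[Si](C(C)C)(C(C)C)C(C)C)[C@H]1Oc2c(OC)cc(CCCO[Si](C)(C)C(C)(C)C)cc2[C@H]1CO
F3 | step 22 | (S)-2-aryloxy-3-(TBS-oxy)propanal | O=C[C@H](CO[Si](C)(C)C(C)(C)C)Oc1c(OC)cc(cc1OC)[C@@H]1Oc2c(OC)cc(CCCO[Si](C)(C)C(C)(C)C)cc2[C@@H]1CO[Si](C)(C)C(C)(C)C
F4 | step 18 | methyl (R)-3-(TBS-oxy)-2-(trifluoromethylsulfonyloxy)propanoate | COC(=O)[C@H](OS(=O)(=O)C(F)(F)F)CO[Si](C)(C)C(C)(C)C
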